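The bonds that matter are C9–C10 and O–C10 of the oxygen-bridged ten-membered ring. Cutting them takes the bicycle back to a plain six-membered cyclic ether. The feature exploited is the furanone oxygen spanning C3 and C10 of the carbocycle (an 11-oxabicyclo[6.2.1]undecane) with quaternary C10 beside the C1 ketone. In one operation a copper carbenoid generated at C10 is trapped by the dihydropyran oxygen and the oxonium ylide rearranges [2,3] across the C7 vinyl group, building the furanone ring, the carbocycle and C10. The precursor, diazoketone 21, is an all-cis 2-vinyl-3-silyloxy-3,6-dihydro-2H-pyran bearing a 3-diazobutan-2-one arm, made from L-tartrate by glycolate alkylation and ring-closing metathesis.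

Key step: step 14

Remark: atoms are numbered C1–C15 as in the germacrane skeleton of the target (the bridging oxygen sits on C3 and C10, O6 is the lactone oxygen, C11–C13 are the methylene-lactone carbons); TBS = tert-butyldimethylsilyl.
Assumption: diazoethane is used as a freshly prepared ethereal solution (from commercial N-ethyl-N-nitrosourea and aqueous KOH); its preparation is not counted as a step.
Assumption: the ring expansion gives the Z C7=C8 alkene drawn for 23; step 18 translates this geometry into the C7/C8 configuration by anti addition.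

Step 1
Reactants: 1 dimethyl (4R,5R)-2,2-dimethyl-1,3-dioxolane-4,5-dicarboxylate (dimethyl 2,3-O-isopropylidene-L-tartrate)
Product: 3 (4S,5S)-2,2-dimethyl-4,5-divinyl-1,3-dioxolane, via dialdehyde 2 (not isolated)
Conditions: DIBAL-H (2.1 equiv), toluene, −78 °C; then Ph3P=CH2 (Ph3PCH3Br, KHMDS), THF, −78 °C → rt
Reagents that add atoms: methyltriphenylphosphonium bromide, C[P+](c1ccccc1)(c1ccccc1)c1ccccc1.[Br-]
Why: DIBAL-H stops at the aluminium hemiacetal at −78 °C and the in-situ Wittig methylenation consumes each aldehyde as it is released, so the epimerisable dialdehyde never accumulates and both tartrate stereocentres (the future C6 and C7) are carried over unchanged.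

Step 2
Reactants: 3 (4S,5S)-2,2-dimethyl-4,5-divinyl-1,3-dioxolane
Product: 4 (3S,4S)-hexa-1,5-diene-3,4-diol
Conditions: 1 M aq. HCl, THF, 40 °C
Reagents that add atoms: none
Why: Acid-catalysed acetal hydrolysis frees the C2-symmetric threo diol without touching the carbinol centres.

Step 3
Reactants: 4 (3S,4S)-hexa-1,5-diene-3,4-diol
Product: 5 (3S,4S)-4-(TBSO)hexa-1,5-dien-3-ol
Conditions: NaH (1.0 equiv), THF, 0 °C → rt; TBSCl (1.0 equiv)
Reagents that add atoms: tert-butyldimethylsilyl chloride, CC(C)(C)[Si](C)(C)Cl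
Why: Monosilylation through the monosodium alkoxide (McDougal conditions) should stop after one silyl group, and because the diol is C2-symmetric either hydroxyl gives the same compound.

Step 4
Reactants: 5 (3S,4S)-4-(TBSO)hexa-1,5-dien-3-ol; 6 bromoacetic acid
Product: 7 2-{[(3S,4S)-4-(TBSO)hexa-1,5-dien-3-yl]oxy}acetic acid
Conditions: NaH (3 equiv), THF, 0 °C → rt; aq. HCl work-up
Reagents that add atoms: none
Why: Williamson etherification of the sodium alkoxide with sodium bromoacetate puts the glycolate on the future O–C7 oxygen, and a 1,2-silyl shift between the two oxygens would be degenerate.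

Step 5
Reactants: 7 2-{[(3S,4S)-4-(TBSO)hexa-1,5-dien-3-yl]oxy}acetic acid; 8 (S)-4-benzyl-1,3-oxazolidin-2-one
Product: 10 (4S)-4-benzyl-3-(2-{[(3S,4S)-4-(TBSO)hexa-1,5-dien-3-yl]oxy}acetyl)-1,3-oxazolidin-2-one, via mixed pivalic anhydride 9 (not isolated)
Conditions: PivCl, Et3N, THF, −78 → 0 °C; then 8/n-BuLi, THF, −78 → 0 °C
Reagents that add atoms: none
Why: Standard N-acylation of the lithiated Evans oxazolidinone by the mixed pivalic anhydride attaches the auxiliary that will control C3.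

Step 6
Reactants: 10 (4S)-4-benzyl-3-(2-{[(3S,4S)-4-(TBSO)hexa-1,5-dien-3-yl]oxy}acetyl)-1,3-oxazolidin-2-one; 11 tert-butyl bromoacetate
Product: 12 tert-butyl (3R)-4-[(4S)-4-benzyl-2-oxo-1,3-oxazolidin-3-yl]-4-oxo-3-{[(3S,4S)-4-(TBSO)hexa-1,5-dien-3-yl]oxy}butanoate
Conditions: NaHMDS (1.3 equiv), THF, −78 °C; 11 (4 equiv), −78 → −45 °C
Reagents that add atoms: none
Why: Evans-type glycolate alkylation, in which the chelated sodium (Z)-enolate is alkylated on the face away from the benzyl group, sets C3 as R under auxiliary control and brings in C2 and C1.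

Step 7
Reactants: 12 tert-butyl (3R)-4-[(4S)-4-benzyl-2-oxo-1,3-oxazolidin-3-yl]-4-oxo-3-{[(3S,4S)-4-(TBSO)hexa-1,5-dien-3-yl]oxy}butanoate
Product: 13 tert-butyl (3R)-4-[methoxy(methyl)amino]-4-oxo-3-{[(3S,4S)-4-(TBSO)hexa-1,5-dien-3-yl]oxy}butanoate
Conditions: MeNHOMe·HCl, AlMe3, CH2Cl2, 0 °C → rt
Reagents that add atoms: N,O-dimethylhydroxylamine hydrochloride, CNOC.Cl
Why: Weinreb transamidation with the aluminium amide opens only the activated exocyclic imide carbonyl, leaving the tert-butyl ester intact and returning the auxiliary.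

Step 8
Reactants: 13 tert-butyl (3R)-4-[methoxy(methyl)amino]-4-oxo-3-{[(3S,4S)-4-(TBSO)hexa-1,5-dien-3-yl]oxy}butanoate
Product: 14 tert-butyl (3R)-4-oxo-3-{[(3S,4S)-4-(TBSO)hexa-1,5-dien-3-yl]oxy}pentanoate
Conditions: MeMgBr (1.5 equiv), THF, 0 °C
Reagents that add atoms: methylmagnesium bromide, C[Mg]Br
Why: Weinreb ketone synthesis, where the chelated tetrahedral adduct prevents over-addition and the hindered tert-butyl ester does not react at 0 °C, gives the methyl ketone that carries C4 and C15.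

Step 9
Reactants: 14 tert-butyl (3R)-4-oxo-3-{[(3S,4S)-4-(TBSO)hexa-1,5-dien-3-yl]oxy}pentanoate
Product: 15 tert-butyl (3R)-4-methyl-3-{[(3S,4S)-4-(TBSO)hexa-1,5-dien-3-yl]oxy}pent-4-enoate
Conditions: Ph3PCH3Br, KHMDS, THF, −78 → 0 °C
Reagents that add atoms: methyltriphenylphosphonium bromide, C[P+](c1ccccc1)(c1ccccc1)c1ccccc1.[Br-]
Why: Wittig methylenation of the methyl ketone at low temperature should give the 1,1-disubstituted C4 alkene faster than the α-alkoxy centre C3 can enolise.

Step 10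
Reactants: 15 tert-butyl (3R)-4-methyl-3-{[(3S,4S)-4-(TBSO)hexa-1,5-dien-3-yl]oxy}pent-4-enoate
Product: 16 tert-butyl (3R)-3-{[(3S,4S)-4-hydroxyhexa-1,5-dien-3-yl]oxy}-4-methylpent-4-enoate
Conditions: HF·pyridine, pyridine, THF, 0 °C → rt
Reagents that add atoms: none
Why: Fluoride desilylation frees the C6 hydroxyl, which is needed to steer the metathesis, while the tert-butyl ester and the allylic ether are inert to buffered HF.

Step 11
Reactants: 16 tert-butyl (3R)-3-{[(3S,4S)-4-hydroxyhexa-1,5-dien-3-yl]oxy}-4-methylpent-4-enoate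
Product: 17 tert-butyl 2-[(2S,3S,6R)-3-hydroxy-5-methyl-2-vinyl-3,6-dihydro-2H-pyran-6-yl]acetate
Conditions: Grubbs II (5 mol %), CH2Cl2 (5 mM), 40 °C
Reagents that add atoms: none
Why: Ring-closing metathesis in which the free allylic hydroxyl accelerates loading of ruthenium onto the adjacent C5 vinyl group, so closure onto the isopropenyl group should give the six-membered dihydropyran (C4=C5) in preference to the five-membered ring that the C8 vinyl group would give.

Step 12
Reactants: 17 tert-butyl 2-[(2S,3S,6R)-3-hydroxy-5-methyl-2-vinyl-3,6-dihydro-2H-pyran-6-yl]acetate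
Product: 19 2-[(2S,3S,6R)-3-(TBSO)-5-methyl-2-vinyl-3,6-dihydro-2H-pyran-6-yl]acetic acid, via silyl ester 18 (not isolated)
Conditions: TBSOTf (3 equiv), 2,6-lutidine, CH2Cl2, 0 °C → rt; then K2CO3, MeOH/THF/H2O, rt
Reagents that add atoms: tert-butyldimethylsilyl triflate, CC(C)(C)[Si](C)(C)OS(=O)(=O)C(F)(F)F
Why: The silyl triflate silylates the alcohol and converts the tert-butyl ester into the silyl ester with loss of isobutene, and mild carbonate methanolysis then cleaves only the labile silyl ester, so the acid is unmasked without strong acid.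

Step 13
Reactants: 19 2-[(2S,3S,6R)-3-(TBSO)-5-methyl-2-vinyl-3,6-dihydro-2H-pyran-6-yl]acetic acid
Product: 21 3-diazo-1-[(2S,3S,6R)-3-(TBSO)-5-methyl-2-vinyl-3,6-dihydro-2H-pyran-6-yl]butan-2-one, via mixed carbonic anhydride 20 (not isolated)
Conditions: i-BuOCOCl, Et3N, Et2O, −20 °C; then CH3CHN2 (Et2O), −20 → 0 °C
Reagents that add atoms: diazoethane, CC=[N+]=[N-]
Why: Acylation of diazoethane by the mixed carbonic anhydride (the first stage of an Arndt–Eistert sequence) gives the α-methyl diazoketone with C10 and C14 under neutral conditions that the silyl ether and the allylic ether tolerate.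

Step 14
Reactants: 21 3-diazo-1-[(2S,3S,6R)-3-(TBSO)-5-methyl-2-vinyl-3,6-dihydro-2H-pyran-6-yl]butan-2-one
Product: 23 (1R,2Z,4R,5Z,8R)-4-(TBSO)-2,8-dimethyl-11-oxabicyclo[6.2.1]undeca-2,5-dien-9-one, via oxonium ylide 22 (not isolated)
Conditions: Cu(hfacac)2 (5 mol %), CH2Cl2, reflux, slow addition of 21 (final 5 mM)
Reagents that add atoms: none
Why: Cu(hfacac)2 decomposes the diazoketone to an electrophilic copper carbenoid at C10, a lone pair of the ring oxygen adds to it to give the cis-fused bicyclic oxonium ylide 22, and a concerted suprafacial [2,3]-sigmatropic shift through the five-centre array C10–O–C7–C8–C9 forms C9–C10 while O–C7 breaks. The closest known reaction type is the copper-catalysed oxonium ylide formation/[2,3] ring expansion of 2-vinyl tetrahydropyranyl diazoketones to 11-oxabicyclo[6.2.1]undecenones. The dihydrofuranone ring is closed by attack of oxygen on the carbenoid carbon tethered three atoms away (a five-membered closure at the metal carbene), and the ten-membered carbocycle is closed by the sigmatropic C9–C10 bond formation, a three-atom ring expansion of the six-membered ether through an envelope transition state. C10 is set by substrate control from C3, because the two-carbon tether makes the ylide cis-fused and the cis C7 vinyl group can only reach the same face, so the oxygen bridge ends cis and C10 is R. The new C7=C8 bond should be Z, the geometry best accommodated in the nine-membered oxacycle that already holds the Z C4=C5 bond. The step needs capture by oxygen to outrun 1,2-hydride shift of the methyl carbenoid, cyclopropanation of C4=C5 and [1,2]-shift, and the five-membered reach to the Lewis-basic ether oxygen, the weakly nucleophilic silyl ether at C6 and the electron-poor hexafluoroacetylacetonate ligands should secure this.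

Step 15
Reactants: 23 (1R,2Z,4R,5Z,8R)-4-(TBSO)-2,8-dimethyl-11-oxabicyclo[6.2.1]undeca-2,5-dien-9-one
Product: 25 (2Z,4R,5Z,8R)-4-(TBSO)-2,8-dimethyl-11-oxabicyclo[6.2.1]undeca-1(10),2,5-trien-9-one, via trimethylsilyl enol ether 24 (not isolated)
Conditions: TMSOTf, Et3N, CH2Cl2, 0 °C; then Pd(OAc)2 (1.1 equiv), MeCN, rt
Reagents that add atoms: none
Why: Saegusa–Ito oxidation, in which the ketone can enolise only towards C2 because C10 is quaternary and syn β-hydride elimination of H3 from the palladium enolate gives the 3(2H)-furanone, also turns C4=C5 into an electron-poor dienone alkene before the gold step.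

Step 16
Reactants: 25 (2Z,4R,5Z,8R)-4-(TBSO)-2,8-dimethyl-11-oxabicyclo[6.2.1]undeca-1(10),2,5-trien-9-one
Product: 26 (2Z,4R,5Z,8R)-4-hydroxy-2,8-dimethyl-11-oxabicyclo[6.2.1]undeca-1(10),2,5-trien-9-one
Conditions: HF·pyridine, pyridine, THF, 0 °C
Reagents that add atoms: none
Why: Fluoride desilylation of the doubly allylic silyl ether releases the C6 alcohol under mildly acidic conditions that the dienone tolerates.

Step 17
Reactants: 26 (2Z,4R,5Z,8R)-4-hydroxy-2,8-dimethyl-11-oxabicyclo[6.2.1]undeca-1(10),2,5-trien-9-one; 27 propargyl bromide (3-bromoprop-1-yne)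
Product: 28 (2Z,4R,5Z,8R)-2,8-dimethyl-4-(prop-2-yn-1-yloxy)-11-oxabicyclo[6.2.1]undeca-1(10),2,5-trien-9-one
Conditions: NaH (1.1 equiv), 27 (3 equiv), Bu4NI (cat.), THF, 0 °C
Reagents that add atoms: none
Why: Williamson etherification of the sodium alkoxide with the reactive propargylic bromide at 0 °C brings in C11–C13 as a 1,6-enyne tether on O6.

Step 18
Reactants: 28 (2Z,4R,5Z,8R)-2,8-dimethyl-4-(prop-2-yn-1-yloxy)-11-oxabicyclo[6.2.1]undeca-1(10),2,5-trien-9-one
Product: 29 (4Z,6S,7S,8R,10R)-8-hydroxy-3,10:6,12-diepoxygermacra-2,4,11(13)-trien-1-one (trans-fused 3-methylene-tetrahydrofuran on C6/C7, free 8-OH)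
Conditions: [JohnPhosAu(MeCN)]SbF6 (5 mol %), 1,4-dioxane/H2O (10:1), rt
Reagents that add atoms: water, O
Why: Gold(I)-catalysed hydroxycyclisation of the 1,6-enyne, in which the π-activated alkyne is attacked 5-exo-dig only by the electron-rich C7=C8 bond (the dienone C4=C5 bond is deactivated) on the face where O6 sits, gives the trans-fused ring at C7 because the ring carbon C5 is forced onto the other face, and water opens the cyclopropyl gold carbene at C8 anti, so the Z alkene is translated into 7S,8R before protodeauration leaves the exocyclic methylene.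

Step 19
Reactants: 30 tert-butyl acrylate; 31 acetaldehyde
Product: 32 tert-butyl 3-hydroxy-2-methylidenebutanoate (racemic)
Conditions: DABCO (0.2 equiv), neat, rt, 7 d
Reagents that add atoms: none
Why: Morita–Baylis–Hillman reaction of the acrylate with acetaldehyde under DABCO catalysis gives the racemic allylic alcohol, whose stereocentre is removed two steps later.

Step 20
Reactants: 32 tert-butyl 3-hydroxy-2-methylidenebutanoate
Product: 33 tert-butyl 3-acetoxy-2-methylidenebutanoate (racemic)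
Conditions: Ac2O, pyridine, DMAP (cat.), CH2Cl2, 0 °C → rt
Reagents that add atoms: acetic anhydride, CC(=O)OC(C)=O
Why: Routine DMAP-catalysed acetylation of the secondary allylic alcohol.

Step 21
Reactants: 33 tert-butyl 3-acetoxy-2-methylidenebutanoate
Product: 34 tert-butyl (2E)-2-(acetoxymethyl)but-2-enoate
Conditions: DABCO (0.2 equiv), THF, reflux
Reagents that add atoms: none
Why: DABCO-catalysed SN2′–SN2′ transposition of the Baylis–Hillman acetate gives the conjugated trisubstituted alkene under thermodynamic control, which should be the E isomer (methyl trans to the ester) as in tiglates.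

Step 22
Reactants: 34 tert-butyl (2E)-2-(acetoxymethyl)but-2-enoate
Product: 35 (2E)-2-(acetoxymethyl)but-2-enoic acid
Conditions: TFA/CH2Cl2 (1:4), 0 °C → rt
Reagents that add atoms: none
Why: Acidolysis of the tert-butyl ester (loss of isobutene) leaves the allylic acetate and the enoate untouched.

Step 23
Reactants: 29 (4Z,6S,7S,8R,10R)-8-hydroxy-3,10:6,12-diepoxygermacra-2,4,11(13)-trien-1-one; 35 (2E)-2-(acetoxymethyl)but-2-enoic acid
Product: 36 (4Z,6S,7S,8R,10R)-8-{[(2E)-2-(acetoxymethyl)but-2-enoyl]oxy}-3,10:6,12-diepoxygermacra-2,4,11(13)-trien-1-one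
Conditions: DCC, DMAP (0.1 equiv), CH2Cl2, 0 °C → rt
Reagents that add atoms: none
Why: Steglich esterification of the single free hydroxyl (C8) with only catalytic DMAP, the E enoate being the stable geometry so that no isomerisation is expected.

Step 24
Reactants: 36 (4Z,6S,7S,8R,10R)-8-{[(2E)-2-(acetoxymethyl)but-2-enoyl]oxy}-3,10:6,12-diepoxygermacra-2,4,11(13)-trien-1-one
Product: 37 (4Z,6S,7S,8R,10R)-8-{[(2E)-2-(acetoxymethyl)but-2-enoyl]oxy}-3,10-epoxy-1-oxogermacra-2,4,11(13)-trien-12,6-olide (target)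
Conditions: CrO3·3,5-dimethylpyrazole (excess), CH2Cl2, −20 °C
Reagents that add atoms: chromium trioxide, O=[Cr](=O)=O
Why: Chromium(VI) allylic oxidation of the cyclic allylic ether, where C12–H is the only C–H that is both α to oxygen and allylic to an electron-rich alkene, converts the 3-methylene-tetrahydrofuran into the α-methylene-γ-butyrolactone.

Compound list
1 | dimethyl (4R,5R)-2,2-dimethyl-1,3-dioxolane-4,5-dicarboxylate | COC(=O)[C@@H]1OC(C)(C)O[C@H]1C(=O)OC | starting material
2 | (4R,5R)-2,2-dimethyl-1,3-dioxolane-4,5-dicarbaldehyde | O=C[C@@H]1OC(C)(C)O[C@H]1C=O | intermediate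
3 | (4S,5S)-2,2-dimethyl-4,5-divinyl-1,3-dioxolane | C=C[C@@H]1OC(C)(C)O[C@H]1C=C | intermediate
4 | (3S,4S)-hexa-1,5-diene-3,4-diol | C=C[C@H](O)[C@@H](O)C=C | intermediate
5 | (3S,4S)-4-(TBSO)hexa-1,5-dien-3-ol | C=C[C@H](O)[C@@H](O[Si](C)(C)C(C)(C)C)C=C | intermediate
6 | bromoacetic acid | OC(=O)CBr | starting material
7 | 2-{[(3S,4S)-4-(TBSO)hexa-1,5-dien-3-yl]oxy}acetic acid | C=C[C@H](OCC(=O)O)[C@@H](O[Si](C)(C)C(C)(C)C)C=C | intermediate
8 | (S)-4-benzyl-1,3-oxazolidin-2-one | O=C1N[C@@H](Cc2ccccc2)CO1 | starting material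
9 | mixed pivalic anhydride of 7 | C=C[C@H](OCC(=O)OC(=O)C(C)(C)C)[C@@H](O[Si](C)(C)C(C)(C)C)C=C | intermediate
10 | (4S)-4-benzyl-3-(2-{[(3S,4S)-4-(TBSO)hexa-1,5-dien-3-yl]oxy}acetyl)-1,3-oxazolidin-2-one | C=C[C@H](OCC(=O)N1[C@@H](Cc2ccccc2)COC1=O)[C@@H](O[Si](C)(C)C(C)(C)C)C=C | intermediate
11 | tert-butyl bromoacetate | CC(C)(C)OC(=O)CBr | starting material
12 | tert-butyl (3R)-4-[(4S)-4-benzyl-2-oxo-1,3-oxazolidin-3-yl]-4-oxo-3-{[(3S,4S)-4-(TBSO)hexa-1,5-dien-3-yl]oxy}butanoate | C=C[C@H](O[C@H](CC(=O)OC(C)(C)C)C(=O)N1[C@@H](Cc2ccccc2)COC1=O)[C@@H](O[Si](C)(C)C(C)(C)C)C=C | intermediate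
13 | tert-butyl (3R)-4-[methoxy(methyl)amino]-4-oxo-3-{[(3S,4S)-4-(TBSO)hexa-1,5-dien-3-yl]oxy}butanoate | C=C[C@H](O[C@H](CC(=O)OC(C)(C)C)C(=O)N(C)OC)[C@@H](O[Si](C)(C)C(C)(C)C)C=C | intermediate
14 | tert-butyl (3R)-4-oxo-3-{[(3S,4S)-4-(TBSO)hexa-1,5-dien-3-yl]oxy}pentanoate | C=C[C@H](O[C@H](CC(=O)OC(C)(C)C)C(C)=O)[C@@H](O[Si](C)(C)C(C)(C)C)C=C | intermediate
15 | tert-butyl (3R)-4-methyl-3-{[(3S,4S)-4-(TBSO)hexa-1,5-dien-3-yl]oxy}pent-4-enoate | C=C[C@H](O[C@H](CC(=O)OC(C)(C)C)C(C)=C)[C@@H](O[Si](C)(C)C(C)(C)C)C=C | intermediate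
16 | tert-butyl (3R)-3-{[(3S,4S)-4-hydroxyhexa-1,5-dien-3-yl]oxy}-4-methylpent-4-enoate | C=C[C@H](O[C@H](CC(=O)OC(C)(C)C)C(C)=C)[C@@H](O)C=C | intermediate
17 | tert-butyl 2-[(2S,3S,6R)-3-hydroxy-5-methyl-2-vinyl-3,6-dihydro-2H-pyran-6-yl]acetate | CC(C)(C)OC(=O)C[C@H]1O[C@@H](C=C)[C@@H](O)C=C1C | intermediate
18 | tert-butyldimethylsilyl 2-[(2S,3S,6R)-3-(TBSO)-5-methyl-2-vinyl-3,6-dihydro-2H-pyran-6-yl]acetate | CC(C)(C)[Si](C)(C)OC(=O)C[C@H]1O[C@@H](C=C)[C@@H](O[Si](C)(C)C(C)(C)C)C=C1C | intermediate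
19 | 2-[(2S,3S,6R)-3-(TBSO)-5-methyl-2-vinyl-3,6-dihydro-2H-pyran-6-yl]acetic acid | OC(=O)C[C@H]1O[C@@H](C=C)[C@@H](O[Si](C)(C)C(C)(C)C)C=C1C | intermediate
20 | isobutyl carbonic anhydride of 19 | CC(C)COC(=O)OC(=O)C[C@H]1O[C@@H](C=C)[C@@H](O[Si](C)(C)C(C)(C)C)C=C1C | intermediate
21 | 3-diazo-1-[(2S,3S,6R)-3-(TBSO)-5-methyl-2-vinyl-3,6-dihydro-2H-pyran-6-yl]butan-2-one (all-cis; key-step precursor) | CC(=[N+]=[N-])C(=O)C[C@H]1O[C@@H](C=C)[C@@H](O[Si](C)(C)C(C)(C)C)C=C1C | intermediate
22 | cis-fused bicyclic oxonium ylide (five-membered ylide ring on the dihydropyran oxygen, carbanion at C10) | C[C-]1C(=O)C[C@@H]2C(C)=C[C@H](O[Si](C)(C)C(C)(C)C)[C@H](C=C)[O+]12 | intermediate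
23 | (1R,2Z,4R,5Z,8R)-4-(TBSO)-2,8-dimethyl-11-oxabicyclo[6.2.1]undeca-2,5-dien-9-one (key-step product) | C1/C=C\[C@@H](O[Si](C)(C)C(C)(C)C)/C=C(/C)[C@H]2CC(=O)[C@]1(C)O2 | intermediate
24 | (1R,2Z,4R,5Z,8R)-4-(TBSO)-2,8-dimethyl-9-(trimethylsilyloxy)-11-oxabicyclo[6.2.1]undeca-2,5,9-triene | C1/C=C\[C@@H](O[Si](C)(C)C(C)(C)C)/C=C(/C)[C@H]2C=C(O[Si](C)(C)C)[C@]1(C)O2 | intermediate
25 | (2Z,4R,5Z,8R)-4-(TBSO)-2,8-dimethyl-11-oxabicyclo[6.2.1]undeca-1(10),2,5-trien-9-one | C1/C=C\[C@@H](O[Si](C)(C)C(C)(C)C)/C=C(/C)C2=CC(=O)[C@]1(C)O2 | intermediate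
26 | (2Z,4R,5Z,8R)-4-hydroxy-2,8-dimethyl-11-oxabicyclo[6.2.1]undeca-1(10),2,5-trien-9-one | C1/C=C\[C@@H](O)/C=C(/C)C2=CC(=O)[C@]1(C)O2 | intermediate
27 | propargyl bromide (3-bromoprop-1-yne) | C#CCBr | starting material
28 | (2Z,4R,5Z,8R)-2,8-dimethyl-4-(prop-2-yn-1-yloxy)-11-oxabicyclo[6.2.1]undeca-1(10),2,5-trien-9-one | C1/C=C\[C@@H](OCC#C)/C=C(/C)C2=CC(=O)[C@]1(C)O2 | intermediate
29 | (4Z,6S,7S,8R,10R)-8-hydroxy-3,10:6,12-diepoxygermacra-2,4,11(13)-trien-1-one | C=C1CO[C@H]2/C=C(/C)C3=CC(=O)[C@@](C)(C[C@@H](O)[C@H]12)O3 | intermediate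
30 | tert-butyl acrylate | C=CC(=O)OC(C)(C)C | starting material
31 | acetaldehyde | CC=O | starting material
32 | tert-butyl 3-hydroxy-2-methylidenebutanoate (racemic) | CC(O)C(=C)C(=O)OC(C)(C)C | intermediate
33 | tert-butyl 3-acetoxy-2-methylidenebutanoate (racemic) | CC(OC(C)=O)C(=C)C(=O)OC(C)(C)C | intermediate
34 | tert-butyl (2E)-2-(acetoxymethyl)but-2-enoate | C/C=C(\COC(C)=O)C(=O)OC(C)(C)C | intermediate
35 | (2E)-2-(acetoxymethyl)but-2-enoic acid | C/C=C(\COC(C)=O)C(=O)O | intermediate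
36 | (4Z,6S,7S,8R,10R)-8-{[(2E)-2-(acetoxymethyl)but-2-enoyl]oxy}-3,10:6,12-diepoxygermacra-2,4,11(13)-trien-1-one | C=C1CO[C@H]2/C=C(/C)C3=CC(=O)[C@@](C)(C[C@@H](OC(=O)/C(=C/C)COC(C)=O)[C@H]12)O3 | intermediate
37 | (4Z,6S,7S,8R,10R)-8-{[(2E)-2-(acetoxymethyl)but-2-enoyl]oxy}-3,10-epoxy-1-oxogermacra-2,4,11(13)-trien-12,6-olide | C=C1C(=O)O[C@H]2/C=C(/C)C3=CC(=O)[C@@](C)(C[C@@H](OC(=O)/C(=C/C)COC(C)=O)[C@H]12)O3 | target

Total step count: 24 (20 in the main line, 4 for the side-chain acid).
Longest linear sequence: 20 steps (steps 1–18, 23 and 24).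

Steps most likely to fail

Step 14. What may go wrong: the copper carbenoid is lost by 1,2-hydride migration from its methyl group, or it adds to the neighbouring C4=C5 bond before the ring oxygen captures it. The fallback sets out from 19 and returns at 23; it takes the β-hydrogens away from the carbenoid and makes the C10 methyl afterwards. Acid 19 is homologated (carbonyldiimidazole, then magnesium methyl malonate) to the methyl β-keto ester F1. Diazo transfer (p-ABSA, Et3N) gives the diazo keto ester F2. The same oxonium ylide [2,3] ring expansion (Cu(hfacac)2 or Rh2(OAc)4), now from an acceptor/acceptor carbenoid that cannot shift hydride, should give the bridged keto ester F3. LiAlH4 reduces ketone and ester to the diol F4, and the primary hydroxyl is tosylated selectively to the tosylate F5. LiEt3BH removes the sulfonate to leave the C10 methyl in the alcohol F6, and Dess–Martin oxidation of F6 gives 23.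

Step 18. What may go wrong: the alkyne is hydrated, or the enyne rearranges without capture of water, because the Z C7=C8 bond held in the macrocycle does not reach the gold-bound alkyne in the 5-exo geometry. The fallback sets out from 26 and returns at 29; it closes the same ring by a radical instead of a π-acid. Alcohol 26 is alkylated with 2,3-dibromopropene (NaH, THF, 0 °C) to the 2-bromoallyl ether F7. Bu3SnH under dry air (oxygenative vinyl-radical cyclisation) should then form the C7–C11 bond 5-exo and trap the C8 radical with oxygen, giving 29 after reduction of the hydroperoxide.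

Step 24. What may go wrong: poor site selectivity or over-oxidation by chromium(VI) at the other activated C–H bonds (C6–H, the C4 methyl), or degradation of the methylene lactone as it forms. The fallback sets out from 36 and returns at 37; it reaches the lactone in two mild stages through the lactol. SeO2/t-BuOOH ene-type hydroxylation of 36 at C12 gives the lactol F8, and TEMPO/PhI(OAc)2 oxidises F8 to 37.

Further compounds
F1 | step 14 | methyl 3-oxo-4-[(2S,3S,6R)-3-(TBSO)-5-methyl-2-vinyl-3,6-dihydro-2H-pyran-6-yl]butanoate | COC(=O)CC(=O)C[C@H]1O[C@@H](C=C)[C@@H](O[Si](C)(C)C(C)(C)C)C=C1C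
F2 | step 14 | methyl 2-diazo-3-oxo-4-[(2S,3S,6R)-3-(TBSO)-5-methyl-2-vinyl-3,6-dihydro-2H-pyran-6-yl]butanoate | COC(=O)C(=[N+]=[N-])C(=O)C[C@H]1O[C@@H](C=C)[C@@H](O[Si](C)(C)C(C)(C)C)C=C1C
F3 | step 14 | methyl (1R,2Z,4R,5Z,8R)-4-(TBSO)-2-methyl-9-oxo-11-oxabicyclo[6.2.1]undeca-2,5-diene-8-carboxylate | C1/C=C\[C@@H](O[Si](C)(C)C(C)(C)C)/C=C(/C)[C@H]2CC(=O)[C@]1(C(=O)OC)O2
F4 | step 14 | 8-(hydroxymethyl)-4-(TBSO)-2-methyl-11-oxabicyclo[6.2.1]undeca-2,5-dien-9-ol (C9 carbinol as a mixture) | C1/C=C\[C@@H](O[Si](C)(C)C(C)(C)C)/C=C(/C)[C@H]2CC(O)[C@]1(CO)O2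
F5 | step 14 | primary p-toluenesulfonate of F4 | C1/C=C\[C@@H](O[Si](C)(C)C(C)(C)C)/C=C(/C)[C@H]2CC(O)[C@]1(COS(=O)(=O)c3ccc(C)cc3)O2
F6 | step 14 | 4-(TBSO)-2,8-dimethyl-11-oxabicyclo[6.2.1]undeca-2,5-dien-9-ol (C9 carbinol as a mixture) | C1/C=C\[C@@H](O[Si](C)(C)C(C)(C)C)/C=C(/C)[C@H]2CC(O)[C@]1(C)O2
F7 | step 18 | (2Z,4R,5Z,8R)-4-[(2-bromoprop-2-en-1-yl)oxy]-2,8-dimethyl-11-oxabicyclo[6.2.1]undeca-1(10),2,5-trien-9-one | C1/C=C\[C@@H](OCC(Br)=C)/C=C(/C)C2=CC(=O)[C@]1(C)O2
F8 | step 24 | C12 lactol of 36 (12-hydroxy-6,12-epoxide; C12 as a mixture) | C=C1C(O)O[C@H]2/C=C(/C)C3=CC(=O)[C@@](C)(C[C@@H](OC(=O)/C(=C/C)COC(C)=O)[C@H]12)O3
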